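The runs were generated by integration from invented constants, noise included.

The trap in a charge of 1.50 equivalents of Q is to call it an excess.

common to all: G 0.20 M
- spring: Q 0.30 M; X 0.81 M; run made earlier
- summer: Q 0.30 M; X 1.5 M; run made earlier
- ochre: Q 0.300 M; X 1.20 M; time 10 d
- green: Q 0.300 M; X 0.600 M; time 10 d

| run | time / d | G / % | J / % |
|---|---|---|---|
| spring | 0.833 | 52.7 | 50.4 |
| spring | 1.67 | 36.7 | 62.4 |
| spring | 2.50 | 32.7 | 68.0 |
| spring | 3.00 | 28.7 | 68.9 |
| spring | 4.00 | 25.9 | 74.9 |
| spring | 5.00 | 23.4 | 76.8 |
| summer | 0.333 | 66.6 | 32.5 |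
| summer | 1.04 | 46.4 | 54.6 |
| summer | 1.67 | 36.9 | 61.2 |
| summer | 2.50 | 31.2 | 70.3 |
| summer | 4.00 | 23.4 | 75.4 |
| summer | 5.00 | 20.8 | 80.1 |

(scatter of a reading: 1 percentage point)

1. part of the G that has reacted at the end, ochre
2. part of the G that has reacted at the end, green
3. what raising the concentration of X from its lowest to its highest value here does to the part of the G that has reacted (changes below 5 percentage points count as none) (it falls / no change / it rises)

In both runs J climbs quickly and then bends: at 4.00 d it reads 74.9% in spring and 75.4% in summer. My working guess is that each G reacted costs two Q, one for J and one lost to something unseen. This gives the two-Q reach, the share of the G that the charged Q can carry to J: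

N = c(Q) / (2 c(G)) = 75.0%

On this guess, an N below 100% makes Q the limiting reagent. X does not enter N, so ochre and green share this value.

One number is not enough, though. Summer J reads 80.1% at 5.00 d, past N, and it gained 9.8 percentage points after 2.50 d. So N marks a shoulder, not a ceiling. I expect both flasks some points beyond it at 10 d, and close together.

The forecast gives 84% for ochre, 83% for green and no change, on the ground that “the rate is practically independent of X here”.

The flask gives 86.1% for ochre and 83.9% for green, a gap of 2.2 points, so no change, as the forecast said.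

    G + Q → Z + J (k = 0.271 M⁻¹ h⁻¹)
    Q + Z ⇌ D, settled at all times (K = 810 M⁻¹)
    Z + X ⇌ L (K = 3.40 M⁻¹, k = 0.433 M⁻¹ h⁻¹)
    Q ⇌ E (K = 0.445, k = 0.0549 h⁻¹)

Z, formed with each J, binds Q as D, which stands at 0.112 M in ochre at 10.0 d, with 3.68% of the charged Q free, and ochre lies 11 points past N. The neighbour of ochre with 0.50 M of G has N = 30.0% and reacts 47.0% of its G, keeping 0.67% of its Q free.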